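I decided to rank these flasks by one number, the warm exposure, and to keep amber and teal in the 5 °C bath until 30 h.

| setting | Tuesday's | Wednesday's | Monday's | Sunday's | amber | red | green | teal | violet |
|---|---|---|---|---|---|---|---|---|---|
| starting material | 0.28 M | 0.28 M | 0.28 M | 0.42 M | 0.28 M (fed, over 30 h) | 0.28 M | 0.28 M | 0.28 M | 0.28 M (fed, over 30 h) |
| second substrate | 0.56 M | 0.28 M | 1.1 M | 0.56 M | 0.560 M | 0.560 M | 0.560 M | 0.560 M | 0.560 M |
| coupling partner | 0.294 M | 0.294 M | 0.294 M | 0.294 M | 0.294 M | 0.294 M (fed, over 30 h) | 0.294 M | 0.294 M | 0.294 M |
| free catalyst | 14 mM | 14 mM | 14 mM | 14 mM | 14 mM | 14 mM | 14 mM | 14 mM | 14 mM |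
| temperature | 10 °C | 25 °C | 10 °C | 25 °C |  | 25 °C | 25 °C |  | 25 °C |
| remark | run made earlier | run made earlier | run made earlier | run made earlier | the addition at 5 °C, then warmed to 25 °C; the feed brings no volume worth counting | all else is in the flask from the start; the feed brings no volume worth counting | everything together at the start | everything together at the start at 5 °C, warmed to 25 °C at 30 h | all else is in the flask from the start; the feed brings no volume worth counting |
| time |  |  |  |  | 40 h | 40 h | 40 h | 40 h | 40 h |

| run | time / h | target / % | over-reaction product / % |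
|---|---|---|---|
| Tuesday's | 12.0 | 6.2 | 0.6 |
| Tuesday's | 25.0 | 10.6 | 1.0 |
| Tuesday's | 40.0 | 14.6 | 2.2 |
| Tuesday's | 48.0 | 16.4 | 3.3 |
| Wednesday's | 12.0 | 18.6 | 5.2 |
| Wednesday's | 25.0 | 22.4 | 16.5 |
| Wednesday's | 40.0 | 18.8 | 29.0 |
| Wednesday's | 50.0 | 16.1 | 37.7 |
| Monday's | 25.0 | 6.8 | 1.2 |
| Monday's | 48.0 | 12.5 | 1.8 |
| Monday's | 96.0 | 16.7 | 3.7 |
| Sunday's | 4.00 | 6.8 | 0.5 |
| Sunday's | 8.00 | 11.6 | 1.5 |
| Sunday's | 20.0 | 17.2 | 5.8 |
| Sunday's | 50.0 | 15.1 | 20.7 |

(standard deviation of a reading: 0.5 percentage points)



- the best flask by share of target in target plus over-reaction product; "all alike" if 1.5 percentage points covers them all (amber / red / green / teal / violet / all alike)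
- share of target in target plus over-reaction product at the end, amber
- share of target in target plus over-reaction product at the end, red
- share of target in target plus over-reaction product at the end, green
- share of target in target plus over-reaction product at the end, teal
- share of target in target plus over-reaction product at the end, violet

Target forms and then turns into over-reaction product, and I took that loss as first order in [target]. From 20.0 h to 50.0 h, Sunday's run, at the flasks' 0.560 M of second substrate and 25 °C, gave 0.0308 /h: the target loss constant, over-reaction product gained per hour per target standing, a reading with the scatter of its points. Tuesday's, at 10 °C, read lower, 0.00741 /h, so I counted warm hours alone, which flatters the cold flasks a little.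

Integrating with x as the constant times the warm time, target made steadily holds a share (1 − e^−x)/x of target plus over-reaction product, and target all present when the warmth begins holds e^−x. My reckoning for amber and teal, warm for 10.0 h, was a bracket from 73.5 % to 86.1 %. Green, warm for 40 h, has 57.5 % as its steady share. Sunday's made product faster in its first 8.00 h than afterwards, so I expected green below that. I placed red and violet above green, without a figure. Don't touch the bath early.

The forecast named amber: amber 86 % (79 % to 91 %), teal 84 %, red 67 %, violet 66 %, green 51 %. Its ground was “Cold holding mainly removes time”.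

Amber came out best at 82.5 %, with teal 79.8 %, red 64.7 %, violet 61.2 % and green 49.4 %. Amber and teal both lay inside the bracket from 0.0308 /h, 73.5 % to 86.1 %, and green lay below 57.5 %.

    starting material + free catalyst ⇌ catalyst intermediate A (K = 1.20 /M, k = 0.871 /M/min, Ea = 68.0 kJ/mol, ΔH = −2.00 kJ/mol)
    coupling partner + catalyst intermediate A → free catalyst + target (k = 0.198 /M/min, Ea = 65.0 kJ/mol)
    second substrate + free catalyst ⇌ catalyst intermediate B (K = 2.72 /M, k = 0.321 /M/min, Ea = 74.0 kJ/mol, ΔH = 1.00 kJ/mol)
    coupling partner + catalyst intermediate B → free catalyst + second product (k = 0.0436 /M/min, Ea = 57.0 kJ/mol)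
    free catalyst + target → free catalyst + over-reaction product (k = 0.0867 /M/min, Ea = 73.0 kJ/mol)
    (constants at 25 °C)

In amber at 40.0 h, second substrate with free catalyst and catalyst intermediate B relaxed with a half-life of 2.52 min, far shorter than the 1.5 h of the onward step with coupling partner. Catalyst intermediate B, the resting state, held 49.6 % of the catalyst there, beside free catalyst at 40.0 % and catalyst intermediate A at 10.4 %.

(The runs come from a simulation for substances that don't exist, noise included.)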